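**Retrosynthetic overview**

- C4 core and aryl units: dimethyl succinate (1), used as its bis(silyl ketene acetal) (2), plus two molecules of O-benzylvanillin (3).
- Key disconnection: the two ArCH(O)–CH(CO2Me) bonds are made in one catalytic asymmetric two-directional Mukaiyama aldol (2 + 2 × 3 → 4), which sets all four stereocentres.
- Only ring (the oxolane), formed once: SN1 cycloetherification between the two benzylic oxygens of 4 gives the all-trans diester 5. The CH2OH carbons stay as esters here so they cannot close a furofuran.
- End game: ester reduction (6), then debenzylation to (+)-neoolivil (7).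

Assumption: the catalyst enantiomer is taken to be the one that gives the (R)-configured centres; the sense of induction is checked on first use.

**Step 1**
Reactants: 1, dimethyl succinate
Product: 2, (1E,3E)-1,4-dimethoxy-1,4-bis(trimethylsilyloxy)buta-1,3-diene (geometric purity not required)
Conditions: TMSCl (2.6 equiv) then LDA (2.3 equiv), THF, −78 °C → rt (internal quench); filter LiCl under Ar, distil
Reagents that add atoms: chlorotrimethylsilane, C[Si](C)(C)Cl
Why: Double kinetic ester enolisation with in-situ O-silylation (silyl ketene acetal formation) outruns Claisen self-condensation and gives the known, distillable bis(ketene silyl acetal); no stereocentre is formed.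

**Step 2**
Reactants: 2, succinate bis(silyl ketene acetal) (1.0 equiv); 3, 4-(benzyloxy)-3-methoxybenzaldehyde (2.2 equiv)
Product: 4, dimethyl (2R,3R)-2,3-bis{(R)-[4-(benzyloxy)-3-methoxyphenyl][(trimethylsilyl)oxy]methyl}butanedioate
Conditions: IDPi (confined BINOL-derived imidodiphosphorimidate Brønsted acid, 2 mol%) of the handedness that gives 4, toluene, −78 → −60 °C, 48 h; Et3N quench; rapid filtration through Et3N-deactivated silica
Reagents that add atoms: none (both TMS groups come from 2)
Why: Proposed new method: a catalytic asymmetric two-directional (double) Mukaiyama aldol of a succinate bis(silyl ketene acetal) — 2 silylates the IDPi acid to a silylium/chiral-anion pair, which O-silylates 3 to a silyloxocarbenium held in the confined anion; C2 of the diene adds through an open antiperiplanar (syn) transition state and silyl transfer back to the anion turns the catalyst over, and the remaining ketene acetal repeats this at C3 under catalyst control, so both C–C bonds and all four stereocentres are set, minor-face events are diverted into a separable meso isomer (Horeau amplification), and the O-silylated product cannot lactonise; the closest known reaction is the silylium-counteranion (IDPi/disulfonimide) catalysed enantioselective Mukaiyama aldol of aromatic aldehydes with mono silyl ketene acetals.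

**Step 3**
Reactants: 4, bis(benzylic silyl ether) diester
Product: 5, dimethyl (2R,3R,4R,5R)-2,5-bis[4-(benzyloxy)-3-methoxyphenyl]oxolane-3,4-dicarboxylate (all-trans)
Conditions: TMSOTf (15 mol%), CH2Cl2 (0.02 M), −78 → −30 °C, 2 h; Et3N quench at −30 °C; chromatography (removes 3,4-cis isomers derived from meso-4)
Reagents that add atoms: none ((TMS)2O is lost)
Why: SN1 cycloetherification — TMSOTf silylates one benzylic OTMS oxygen, (TMS)2O leaves to give a p-benzyloxy-stabilised benzylic cation that is trapped 5-exo by the other silyloxy oxygen, and because closure is reversible both aryl carbons settle trans to the untouched (3R,4R) ester centres, giving the all-trans ring whatever the carbinol configuration in 4.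

**Step 4**
Reactants: 5, all-trans oxolane diester
Product: 6, [(2R,3S,4S,5R)-2,5-bis[4-(benzyloxy)-3-methoxyphenyl]oxolane-3,4-diyl]dimethanol
Conditions: LiAlH4 (3 equiv), THF, 0 °C, 1 h; Rochelle salt work-up
Reagents that add atoms: none
Why: Standard LiAlH4 ester-to-primary-alcohol reduction, faster than enolisation of the β-alkoxy esters at 0 °C, so no stereocentre is touched (C3/C4 change from R to S only through CIP priorities).

**Step 5**
Reactants: 6, bis(benzyl ether) diol
Product: 7, (+)-neoolivil, (2R,3S,4S,5R)-2,5-bis(4-hydroxy-3-methoxyphenyl)oxolane-3,4-diyl]dimethanol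
Conditions: H2 (1 atm), 10% Pd/C, EtOAc, rt, about 1 h, stopped at 2 equiv H2 uptake
Reagents that add atoms: none
Why: Pd-catalysed hydrogenolysis of aryl benzyl ethers is much faster than cleavage of the hindered benzylic ring C–O bonds under these mild aprotic conditions, so both phenols are freed with the four stereocentres intact.

**Compound list**

1 | dimethyl succinate | COC(=O)CCC(=O)OC | starting material
2 | (1E,3E)-1,4-dimethoxy-1,4-bis(trimethylsilyloxy)buta-1,3-diene | C[Si](C)(C)O/C(OC)=C/C=C(\OC)O[Si](C)(C)C | intermediate
3 | 4-(benzyloxy)-3-methoxybenzaldehyde (O-benzylvanillin) | COc1cc(C=O)ccc1OCc1ccccc1 | starting material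
4 | dimethyl (2R,3R)-2,3-bis{(R)-[4-(benzyloxy)-3-methoxyphenyl][(trimethylsilyl)oxy]methyl}butanedioate | COc1cc([C@H](O[Si](C)(C)C)[C@H](C(=O)OC)[C@@H](C(=O)OC)[C@@H](O[Si](C)(C)C)c2ccc(OCc3ccccc3)c(OC)c2)ccc1OCc1ccccc1 | intermediate
5 | dimethyl (2R,3R,4R,5R)-2,5-bis[4-(benzyloxy)-3-methoxyphenyl]oxolane-3,4-dicarboxylate | COc1cc([C@@H]2O[C@@H](c3ccc(OCc4ccccc4)c(OC)c3)[C@H](C(=O)OC)[C@H]2C(=O)OC)ccc1OCc1ccccc1 | intermediate
6 | [(2R,3S,4S,5R)-2,5-bis[4-(benzyloxy)-3-methoxyphenyl]oxolane-3,4-diyl]dimethanol | COc1cc([C@@H]2O[C@@H](c3ccc(OCc4ccccc4)c(OC)c3)[C@H](CO)[C@H]2CO)ccc1OCc1ccccc1 | intermediate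
7 | (+)-neoolivil, [(2R,3S,4S,5R)-2,5-bis(4-hydroxy-3-methoxyphenyl)oxolane-3,4-diyl]dimethanol | COc1cc([C@@H]2O[C@@H](c3ccc(O)c(OC)c3)[C@H](CO)[C@H]2CO)ccc1O | target

**Total step count:** 5
**Longest linear sequence:** 5 (1 → 2 → 4 → 5 → 6 → 7; 3 is purchased)

**Steps most likely to fail**

1. Step 2 (proposed new double aldol). The second, more hindered addition may be slow or poorly catalyst-controlled, giving more meso isomer.

2. Step 3 (cycloetherification). The ester-flanked benzylic cation could instead eliminate to the benzylidene succinate, attack the other arene (aryltetralin), or lactonise.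
   Fallback: reorder the end game. Reduce 4 to the tetraol with LiAlH4, cap the two primary alcohols as pivalates (this blocks furofuran formation and removes the α-ester hydrogen that drives elimination), close the free 1,4-benzylic diol with CSA or BF3·OEt2, then remove the pivalates with hydride.

3. Step 5 (hydrogenolysis). Over-reduction could open the oxolane at a benzylic C–O bond.
   Fallback: change the phenol protecting group from the start. Use 4-(tert-butyldimethylsilyloxy)-3-methoxybenzaldehyde (vanillin + TBSCl) in step 2 and finish with TBAF/AcOH desilylation instead of hydrogenolysis.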